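**Runs first.** Read the summer and dawn runs: the isomer of the product trails the target early on, so take the order starting material → target → isomer.

common to all: gas 2.6 mM (held)

|  | starting material | second substrate | third substrate | temperature | remark | time |
|---|---|---|---|---|---|---|
| summer | 0.022 M | 0.032 M | 8 mM | −5 °C | run made earlier |  |
| dawn | 0.035 M | 0.032 M | 8 mM | 17 °C | run made earlier |  |
| red | 0.016 M | 0.0320 M | 8.00 mM | 25 °C |  | 2.5 min |
| green | 0.016 M | 0.0320 M | 8.00 mM | −15 °C |  | 2.5 min |
| ochre | 0.016 M | 0.0320 M | 8.00 mM |  | at 25 °C until 80 s, from then on at −15 °C | 2.5 min |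
| blue | 0.016 M | 0.0320 M | 8.00 mM | 5 °C |  | 2.5 min |

summer run (percent of the starting material charged)

| time / min | target / % | isomer of the product / % |
|---|---|---|
| 0.667 | 3.8 | 0.4 |
| 2.00 | 11.0 | 0.2 |
| 4.00 | 22.2 | 4.0 |
| 6.00 | 29.1 | 6.9 |
| 8.00 | 35.1 | 12.4 |

dawn run (percent of the starting material charged)

| time / s | target / % | isomer of the product / % |
|---|---|---|
| 10.0 | 1.2 | 0 |
| 30.0 | 4.3 | 1.0 |
| 60.0 | 6.4 | 4.1 |
| 80.0 | 7.7 | 8.7 |
| 120 | 7.7 | 14.6 |

(scatter of a reading: 0.5 percentage points)

- at the start none of the gas is in solution

* the best flask by share of target in all that became target or isomer of the product; "all alike" if 1.5 percentage points covers them all (red / green / ochre / blue / all alike)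
* share of target in all that became target or isomer of the product, red
* share of target in all that became target or isomer of the product, green
* share of target in all that became target or isomer of the product, ochre
* share of target in all that became target or isomer of the product, blue

**Reading k.** Divide the isomer's gain over the later readings by the mean target and the elapsed time. This gives k, the first-order constant of target → isomer. The summer run reads 0.0733 min⁻¹ and the dawn run reads 1.51 min⁻¹.

**The crossing.** Interpolate ln k linearly in temperature. Blue then comes to 0.725, where N, the isomerisation number, is k times the run time. Below one, the flask is under kinetic control; above one, isomerisation outruns the run. For steady formation, the share of target is (1 − e^−N)/N. Blue sits below the crossing and gets 71.1%. Green comes to 0.0463, a smaller N than blue's, and gets 97.7%.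

**First objection.** Is formation steady? Compute it: the summer total per minute, in fractions of the charge, is 0.0630 min⁻¹ at the first reading and 0.0594 min⁻¹ at the last. Keep the formula.

**Second objection.** Red lies above the dawn temperature, at 11.4, which gives 8.81%. The last dawn reading, an isomer-to-target ratio of 1.90, can't exclude a return from isomer to target. Such a return is absent from the formula, so treat red's figure as a low estimate.

**Ochre's legs.** Add the legs: N = 6.08, nearly all of it from the warm leg. The formula doesn't cover a change of temperature, so place ochre between red and green, without a number.

**The forecast.** It names green: red 14%, green 97%, ochre 33%, blue 71%. Of ochre it says: “This is the least certain value, because it depends on the formation order.” My red figure is lower than its number.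

**The result.** Green is best at 98.1%; blue gives 71.4%, ochre 38.7%, red 23.5%. Red parts furthest from the forecast.

    starting material + coupling partner → target (k = 4.10 M⁻¹ s⁻¹, Ea = 40.0 kJ mol⁻¹)
    second substrate + coupling partner → second product (k = 0.280 M⁻¹ s⁻¹, Ea = 63.0 kJ mol⁻¹)
    third substrate + coupling partner → third product (k = 0.660 M⁻¹ s⁻¹, Ea = 39.0 kJ mol⁻¹)
    target ⇌ isomer of the product (K = 4.90, k = 0.0640 s⁻¹, Ea = 87.0 kJ mol⁻¹, ΔH = −33.0 kJ mol⁻¹)
    gas ⇌ coupling partner, rate k5*(csat - [coupling partner]) (kL = 0.0450 s⁻¹)
    (constants at 25 °C)

**The neighbour.** Repeat green at 0 °C. Scale N from blue: 0.365, below the crossing, so reckon 83.8%. The neighbour flask gives 84.0%, with 18.0% of the charge as target and 3.43% as isomer after 2.50 min.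

(The data are calculated with made-up constants; scatter was added.)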